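**Retrosynthetic overview**
1. Target 26 ⇐ C2 ketone / C10 silyl ether 23, by desilylation, acetylation and hydroxyl-directed ketone reduction.
2. Ring B (seven-membered) is closed last at C1–C10 by a SmI2 Reformatsky aldol of an α-bromo ketone onto an epoxy aldehyde. The trans-fused oxirane is made beforehand on the open chain (Sharpless epoxidation of an E-allylic alcohol) and the ring is closed around it.
3. Side chain: C9–C10 by cross-metathesis, C6–C7 by catalyst-controlled methallylboration; the veratroate goes on early.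
4. Ring A with C4/C5: oxymercuration of the cyclopropane of bicyclo[3.1.0]hexanone 6 gives the C4 tertiary alcohol with inversion and C6 as CH2OH.
5. 6 ⇐ cycloisomerisation (Ph3PAuCl/AgSbF6) of enynol 5 ⇐ asymmetric crotylboration of ynal 3. Ring order: cyclopropane-fused ring A, cyclopropane opening, oxirane, ring B.

Assumption: the SMILES is taken literally; (8R,9R) makes the oxirane trans-fused to the seven-membered ring (C7 and C10 anti across C8–C9, as in an epoxide from an E-alkene), so the epoxide is built on an open chain and the ring is closed around it.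

Numbering: C1–C10 follow daucane numbering (C1 methyl-bearing ring-fusion carbon, C2 acetate carbon, C3, C4 carbinol with isopropyl, C5 ring-fusion CH, C6 veratroate carbon, C7, C8 methyl oxirane carbon, C9 oxirane CH, C10 carbinol). The same locants are used for these atoms in all earlier intermediates.

**Route**

Step 1
Reactants: 1 3-methylbut-1-yne
Product: 3 4-methylpent-2-ynal, via lithium acetylide 2 (not isolated)
Conditions: nBuLi, THF, −78 °C; then DMF, −78 → 0 °C; H2O work-up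
Reagents that add atoms: n-butyllithium, [Li]CCCC; N,N-dimethylformamide, CN(C)C=O
Why: Deprotonation of the terminal alkyne and formylation of the lithium acetylide with DMF gives the ynal after hydrolysis of the hemiaminal; no stereocentre is formed.

Step 2
Reactants: 3 4-methylpent-2-ynal; 4 2-[(2Z)-but-2-en-1-yl]-4,4,5,5-tetramethyl-1,3,2-dioxaborolane
Product: 5 (3S,4R)-3,7-dimethyloct-1-en-5-yn-4-ol
Conditions: (R)-TRIP [(R)-3,3′-bis(2,4,6-triisopropylphenyl)-BINOL hydrogen phosphate] (5 mol %), 4 Å MS, toluene, −30 °C; H2O work-up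
Reagents that add atoms: none
Why: Chiral-phosphoric-acid-catalysed crotylboration through a closed chair transition state: the Z-boronate gives the syn adduct and the (R)-catalyst selects the aldehyde face that gives the 4R carbinol, hence (3S,4R).

Step 3
Reactants: 5 (3S,4R)-3,7-dimethyloct-1-en-5-yn-4-ol
Product: 6 (1R,4S,5S)-4-methyl-1-(propan-2-yl)bicyclo[3.1.0]hexan-3-one
Conditions: Ph3PAuCl (2 mol %), AgSbF6 (2 mol %), CH2Cl2, 23 °C
Reagents that add atoms: none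
Why: Cycloisomerisation of a 5-en-1-yn-3-ol by monovalent gold: the alkene cyclopropanates the activated alkyne through a chair-like transition state with OH and CH3 pseudo-equatorial, so the CH2 bridge forms anti to the methyl group (bridgeheads 1R,5S), and a 1,2-hydride shift of the carbinol hydrogen converts the gold carbene into the ketone.

Step 4
Reactants: 6 (1R,4S,5S)-4-methyl-1-(propan-2-yl)bicyclo[3.1.0]hexan-3-one
Product: 8 (2S,3R,4R)-4-hydroxy-3-(hydroxymethyl)-2-methyl-4-(propan-2-yl)cyclopentan-1-one, via alkylmercury trifluoroacetate 7 (not isolated)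
Conditions: Hg(O2CCF3)2, THF–H2O (4:1), 0 → 23 °C; then DMF, O2 (bubbling), NaBH4, 0 °C
Reagents that add atoms: mercury bis(trifluoroacetate), O=C(O[Hg]OC(=O)C(F)(F)F)C(F)(F)F; water, O; dioxygen, O=O
Why: Cyclopropane oxymercuration followed by oxidative demercuration: divalent mercury attacks the unhindered CH2 corner and breaks the bond to the isopropyl-bearing quaternary carbon, water adds there with inversion so the tertiary OH ends anti to the CH2Hg arm (C4 R, OH cis to H-5), and NaBH4/O2 turns C–Hg into CH2OH faster than borohydride reduces the hindered ketone in DMF.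

Step 5
Reactants: 8 (2S,3R,4R)-4-hydroxy-3-(hydroxymethyl)-2-methyl-4-(propan-2-yl)cyclopentan-1-one
Product: 9 (1S,2R,5S)-2-hydroxy-5-methyl-4-oxo-2-(propan-2-yl)cyclopentane-1-carbaldehyde
Conditions: TEMPO (10 mol %), PhI(OAc)2, CH2Cl2, 23 °C
Reagents that add atoms: none
Why: Oxoammonium (TEMPO) oxidation is selective for the primary alcohol and non-basic, so the tertiary alcohol, the ketone and the α-stereocentre C5 are untouched.

Step 6
Reactants: 9 (1S,2R,5S)-2-hydroxy-5-methyl-4-oxo-2-(propan-2-yl)cyclopentane-1-carbaldehyde; 10 4,4,5,5-tetramethyl-2-(2-methylprop-2-en-1-yl)-1,3,2-dioxaborolane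
Product: 11 (2S,3R,4R)-4-hydroxy-3-[(1R)-1-hydroxy-3-methylbut-3-en-1-yl]-2-methyl-4-(propan-2-yl)cyclopentan-1-one
Conditions: (R)-TRIP (5 mol %), 4 Å MS, toluene, −30 °C; H2O work-up
Reagents that add atoms: none
Why: Chiral-phosphoric-acid-catalysed allylboration (chair transition state) reacts only with the aldehyde in the presence of the ketone and free tertiary OH, and the (R)-catalyst sets C6 as R under catalyst control with the same facial sense as in step 2.

Step 7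
Reactants: 11 (2S,3R,4R)-4-hydroxy-3-[(1R)-1-hydroxy-3-methylbut-3-en-1-yl]-2-methyl-4-(propan-2-yl)cyclopentan-1-one; 12 3,4-dimethoxybenzoyl chloride
Product: 13 (1R)-1-[(1R,2R,5S)-2-hydroxy-5-methyl-4-oxo-2-(propan-2-yl)cyclopentyl]-3-methylbut-3-en-1-yl 3,4-dimethoxybenzoate
Conditions: Et3N, DMAP (10 mol %), CH2Cl2, 0 → 23 °C
Reagents that add atoms: none
Why: DMAP-catalysed acylation esterifies the only secondary alcohol while the tertiary alcohol stays free, so the final C6 ester also serves as the protecting group.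

Step 8
Reactants: 13 (1R)-1-[(1R,2R,5S)-2-hydroxy-5-methyl-4-oxo-2-(propan-2-yl)cyclopentyl]-3-methylbut-3-en-1-yl 3,4-dimethoxybenzoate; 14 (2E)-but-2-enal
Product: 15 (1R,3E)-1-[(1R,2R,5S)-2-hydroxy-5-methyl-4-oxo-2-(propan-2-yl)cyclopentyl]-3-methyl-5-oxopent-3-en-1-yl 3,4-dimethoxybenzoate
Conditions: second-generation Hoveyda–Grubbs catalyst RuCl2(H2IMes)(=CH–C6H4-2-OiPr) (5 mol %), 14 (5 equiv), CH2Cl2, 40 °C
Reagents that add atoms: none
Why: Olefin cross-metathesis of the 1,1-disubstituted alkene with an enal gives the conjugated trisubstituted enal under thermodynamic control, which fixes the E geometry (C7 and C10 anti) that becomes the trans oxirane.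

Step 9
Reactants: 15 (1R,3E)-1-[(1R,2R,5S)-2-hydroxy-5-methyl-4-oxo-2-(propan-2-yl)cyclopentyl]-3-methyl-5-oxopent-3-en-1-yl 3,4-dimethoxybenzoate
Product: 16 (1R,3E)-5-hydroxy-1-[(1R,2R,5S)-2-hydroxy-5-methyl-4-oxo-2-(propan-2-yl)cyclopentyl]-3-methylpent-3-en-1-yl 3,4-dimethoxybenzoate
Conditions: NaBH4, EtOH–CH2Cl2 (3:7), −78 °C
Reagents that add atoms: none
Why: Chemoselective 1,2-reduction: at −78 °C borohydride reduces the aldehyde much faster than the hindered cyclopentanone, giving the E-allylic alcohol without a new stereocentre.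

Step 10
Reactants: 16 (1R,3E)-5-hydroxy-1-[(1R,2R,5S)-2-hydroxy-5-methyl-4-oxo-2-(propan-2-yl)cyclopentyl]-3-methylpent-3-en-1-yl 3,4-dimethoxybenzoate
Product: 17 (1R)-1-[(1R,2R,5S)-2-hydroxy-5-methyl-4-oxo-2-(propan-2-yl)cyclopentyl]-2-[(2R,3R)-3-(hydroxymethyl)-2-methyloxiran-2-yl]ethyl 3,4-dimethoxybenzoate
Conditions: Ti(OiPr)4 (10 mol %), D-(−)-diethyl tartrate (12 mol %), tBuOOH, 4 Å MS, CH2Cl2, −20 °C
Reagents that add atoms: tert-butyl hydroperoxide, CC(C)(C)OO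
Why: Sharpless asymmetric epoxidation with tetravalent titanium: concerted syn oxygen transfer keeps C7 and C10 anti on the oxirane and the D-(−)-tartrate selects the face giving (8R,9R), the same sense as geraniol to (2R,3R)-epoxygeraniol.

Step 11
Reactants: 17 (1R)-1-[(1R,2R,5S)-2-hydroxy-5-methyl-4-oxo-2-(propan-2-yl)cyclopentyl]-2-[(2R,3R)-3-(hydroxymethyl)-2-methyloxiran-2-yl]ethyl 3,4-dimethoxybenzoate
Product: 19 (1R)-1-[(1R,2R,5S)-5-bromo-2-hydroxy-5-methyl-4-oxo-2-(propan-2-yl)cyclopentyl]-2-[(2R,3R)-3-(hydroxymethyl)-2-methyloxiran-2-yl]ethyl 3,4-dimethoxybenzoate, via trilithium enolate 18 (not isolated)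
Conditions: LiN(iPr)2 (3.2 equiv), THF, −78 °C; then NBS, −78 °C; AcOH quench
Reagents that add atoms: lithium diisopropylamide, CC(C)N([Li])C(C)C; N-bromosuccinimide, O=C1CCC(=O)N1Br
Why: Enolate α-bromination: once both hydroxyls are deprotonated, the C4 alkoxide disfavours enolisation toward C3, so the ketone enolises at C1 and bromine enters there anti to the C5 side chain; this centre is erased in step 13.

Step 12
Reactants: 19 (1R)-1-[(1R,2R,5S)-5-bromo-2-hydroxy-5-methyl-4-oxo-2-(propan-2-yl)cyclopentyl]-2-[(2R,3R)-3-(hydroxymethyl)-2-methyloxiran-2-yl]ethyl 3,4-dimethoxybenzoate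
Product: 20 (1R)-1-[(1R,2R,5S)-5-bromo-2-hydroxy-5-methyl-4-oxo-2-(propan-2-yl)cyclopentyl]-2-[(2R,3S)-3-formyl-2-methyloxiran-2-yl]ethyl 3,4-dimethoxybenzoate
Conditions: Dess–Martin periodinane, CH2Cl2, 0 → 23 °C
Reagents that add atoms: none
Why: Dess–Martin oxidation gives the epoxy aldehyde under non-basic conditions that leave the tertiary bromide, the oxirane and all stereocentres intact (the C9 descriptor changes only by priority).

Step 13
Reactants: 20 (1R)-1-[(1R,2R,5S)-5-bromo-2-hydroxy-5-methyl-4-oxo-2-(propan-2-yl)cyclopentyl]-2-[(2R,3S)-3-formyl-2-methyloxiran-2-yl]ethyl 3,4-dimethoxybenzoate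
Product: 23 (1R,4R,5R,6R,8R,9R,10R)-8,9-epoxy-4-hydroxy-2-oxo-10-(triethylsilyloxy)daucan-6-yl 3,4-dimethoxybenzoate, via samarium enolate 21 (not isolated), via samarium aldolate 22 (not isolated)
Conditions: SmI2 (2.2 equiv), THF, −78 °C, slow addition of 20 (final 0.005 M); then Et3SiCl, −78 → 0 °C
Reagents that add atoms: samarium diiodide, I[Sm]I; chlorotriethylsilane, CC[Si](Cl)(CC)CC
Why: Proposed new method: divalent samarium reduces the tertiary α-bromo ketone far faster than the aldehyde, and the resulting trivalent samarium enolate adds to the epoxy aldehyde through a chelated chair (Zimmerman–Traxler) transition state with C9 equatorial, which sets C10 as R; the roughly 130° torsion imposed by the trans oxirane can be spanned only if C10 bonds to the face of C1 opposite to C6, which sets the trans ring fusion (C1 R); the irreversible, strongly exothermic C–C bond formation pays for a strain comparable to that of isolable trans-bicyclo[5.1.0]octane, and the closest known reaction type is the SmI2 intramolecular Reformatsky aldol used to close medium rings.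

Step 14
Reactants: 23 (1R,4R,5R,6R,8R,9R,10R)-8,9-epoxy-4-hydroxy-2-oxo-10-(triethylsilyloxy)daucan-6-yl 3,4-dimethoxybenzoate
Product: 24 (1S,2S,4R,5R,6R,8R,9R,10R)-8,9-epoxy-2,4-dihydroxy-10-(triethylsilyloxy)daucan-6-yl 3,4-dimethoxybenzoate
Conditions: Me4NBH(OAc)3, MeCN–AcOH (4:1), −35 °C
Reagents that add atoms: none
Why: Hydroxyl-directed (Evans–Saksena) reduction: the C4 hydroxyl binds boron and delivers hydride intramolecularly to the face of the C2 ketone it sits on, giving the 1,3-anti diol, i.e. the 2S alcohol (the C1 descriptor changes only by priority).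

Step 15
Reactants: 24 (1S,2S,4R,5R,6R,8R,9R,10R)-8,9-epoxy-2,4-dihydroxy-10-(triethylsilyloxy)daucan-6-yl 3,4-dimethoxybenzoate
Product: 25 (1S,2S,4R,5R,6R,8R,9R,10R)-2-acetoxy-8,9-epoxy-4-hydroxy-10-(triethylsilyloxy)daucan-6-yl 3,4-dimethoxybenzoate
Conditions: Ac2O, DMAP (cat.), pyridine, 0 °C
Reagents that add atoms: acetic anhydride, CC(=O)OC(C)=O
Why: DMAP-catalysed acetylation takes the only free secondary alcohol (C2), because C10 is silylated and the tertiary C4 alcohol does not react at 0 °C.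

Step 16
Reactants: 25 (1S,2S,4R,5R,6R,8R,9R,10R)-2-acetoxy-8,9-epoxy-4-hydroxy-10-(triethylsilyloxy)daucan-6-yl 3,4-dimethoxybenzoate
Product: 26 (1R,2S,4R,5R,6R,8R,9R,10R)-2-acetoxy-8,9-epoxy-4,10-dihydroxydaucan-6-yl 3,4-dimethoxybenzoate
Conditions: Bu4NF, AcOH (1:1), THF, 0 °C
Reagents that add atoms: none
Why: Buffered fluoride desilylation frees the C10 alcohol without acyl migration or opening of the strained oxirane, giving the target.

**Compound list**
1 | 3-methylbut-1-yne | CC(C)C#C | starting material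
2 | (3-methylbut-1-yn-1-yl)lithium | [Li]C#CC(C)C | intermediate
3 | 4-methylpent-2-ynal | CC(C)C#CC=O | intermediate
4 | 2-[(2Z)-but-2-en-1-yl]-4,4,5,5-tetramethyl-1,3,2-dioxaborolane | C/C=C\CB1OC(C)(C)C(C)(C)O1 | starting material
5 | (3S,4R)-3,7-dimethyloct-1-en-5-yn-4-ol | C=C[C@H](C)[C@@H](O)C#CC(C)C | intermediate
6 | (1R,4S,5S)-4-methyl-1-(propan-2-yl)bicyclo[3.1.0]hexan-3-one | C[C@H]1[C@@H]2C[C@@]2(CC1=O)C(C)C | intermediate
7 | {[(1S,2R,5S)-2-hydroxy-5-methyl-4-oxo-2-(propan-2-yl)cyclopentyl]methyl}mercury trifluoroacetate | C[C@H]1[C@H](C[Hg]OC(=O)C(F)(F)F)[C@](O)(C(C)C)CC1=O | intermediate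
8 | (2S,3R,4R)-4-hydroxy-3-(hydroxymethyl)-2-methyl-4-(propan-2-yl)cyclopentan-1-one | C[C@H]1[C@H](CO)[C@](O)(C(C)C)CC1=O | intermediate
9 | (1S,2R,5S)-2-hydroxy-5-methyl-4-oxo-2-(propan-2-yl)cyclopentane-1-carbaldehyde | C[C@H]1[C@H](C=O)[C@](O)(C(C)C)CC1=O | intermediate
10 | 4,4,5,5-tetramethyl-2-(2-methylprop-2-en-1-yl)-1,3,2-dioxaborolane | CC(=C)CB1OC(C)(C)C(C)(C)O1 | starting material
11 | (2S,3R,4R)-4-hydroxy-3-[(1R)-1-hydroxy-3-methylbut-3-en-1-yl]-2-methyl-4-(propan-2-yl)cyclopentan-1-one | C[C@H]1[C@H]([C@H](O)CC(C)=C)[C@](O)(C(C)C)CC1=O | intermediate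
12 | 3,4-dimethoxybenzoyl chloride | COc1ccc(C(Cl)=O)cc1OC | starting material
13 | (1R)-1-[(1R,2R,5S)-2-hydroxy-5-methyl-4-oxo-2-(propan-2-yl)cyclopentyl]-3-methylbut-3-en-1-yl 3,4-dimethoxybenzoate | C[C@H]1[C@H]([C@H](OC(=O)c2ccc(OC)c(OC)c2)CC(C)=C)[C@](O)(C(C)C)CC1=O | intermediate
14 | (2E)-but-2-enal | C/C=C/C=O | starting material
15 | (1R,3E)-1-[(1R,2R,5S)-2-hydroxy-5-methyl-4-oxo-2-(propan-2-yl)cyclopentyl]-3-methyl-5-oxopent-3-en-1-yl 3,4-dimethoxybenzoate | C[C@H]1[C@H]([C@H](OC(=O)c2ccc(OC)c(OC)c2)C/C(C)=C/C=O)[C@](O)(C(C)C)CC1=O | intermediate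
16 | (1R,3E)-5-hydroxy-1-[(1R,2R,5S)-2-hydroxy-5-methyl-4-oxo-2-(propan-2-yl)cyclopentyl]-3-methylpent-3-en-1-yl 3,4-dimethoxybenzoate | C[C@H]1[C@H]([C@H](OC(=O)c2ccc(OC)c(OC)c2)C/C(C)=C/CO)[C@](O)(C(C)C)CC1=O | intermediate
17 | (1R)-1-[(1R,2R,5S)-2-hydroxy-5-methyl-4-oxo-2-(propan-2-yl)cyclopentyl]-2-[(2R,3R)-3-(hydroxymethyl)-2-methyloxiran-2-yl]ethyl 3,4-dimethoxybenzoate | C[C@H]1[C@H]([C@H](OC(=O)c2ccc(OC)c(OC)c2)C[C@@]3(C)O[C@@H]3CO)[C@](O)(C(C)C)CC1=O | intermediate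
18 | trilithium salt of 17 (C1=C2 enolate; C4 and C10 alkoxides) | CC1=C(O[Li])C[C@@](O[Li])(C(C)C)[C@H]1[C@H](OC(=O)c2ccc(OC)c(OC)c2)C[C@@]3(C)O[C@@H]3CO[Li] | intermediate
19 | (1R)-1-[(1R,2R,5S)-5-bromo-2-hydroxy-5-methyl-4-oxo-2-(propan-2-yl)cyclopentyl]-2-[(2R,3R)-3-(hydroxymethyl)-2-methyloxiran-2-yl]ethyl 3,4-dimethoxybenzoate | C[C@]1(Br)[C@H]([C@H](OC(=O)c2ccc(OC)c(OC)c2)C[C@@]3(C)O[C@@H]3CO)[C@](O)(C(C)C)CC1=O | intermediate
20 | (1R)-1-[(1R,2R,5S)-5-bromo-2-hydroxy-5-methyl-4-oxo-2-(propan-2-yl)cyclopentyl]-2-[(2R,3S)-3-formyl-2-methyloxiran-2-yl]ethyl 3,4-dimethoxybenzoate | C[C@]1(Br)[C@H]([C@H](OC(=O)c2ccc(OC)c(OC)c2)C[C@@]3(C)O[C@@H]3C=O)[C@](O)(C(C)C)CC1=O | intermediate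
21 | diiodosamarium C1=C2 enolate formed from 20 by loss of bromide | CC1=C(O[Sm](I)I)C[C@@](O)(C(C)C)[C@H]1[C@H](OC(=O)c2ccc(OC)c(OC)c2)C[C@@]3(C)O[C@@H]3C=O | intermediate
22 | diiodosamarium C10 alkoxide of (1R,4R,5R,6R,8R,9R,10R)-8,9-epoxy-4,10-dihydroxy-2-oxodaucan-6-yl 3,4-dimethoxybenzoate | COc1ccc(C(=O)O[C@@H]2C[C@@]3(C)O[C@@H]3[C@H](O[Sm](I)I)[C@]3(C)C(=O)C[C@@](O)(C(C)C)[C@@H]23)cc1OC | intermediate
23 | (1R,4R,5R,6R,8R,9R,10R)-8,9-epoxy-4-hydroxy-2-oxo-10-(triethylsilyloxy)daucan-6-yl 3,4-dimethoxybenzoate | COc1ccc(C(=O)O[C@@H]2C[C@@]3(C)O[C@@H]3[C@H](O[Si](CC)(CC)CC)[C@]3(C)C(=O)C[C@@](O)(C(C)C)[C@@H]23)cc1OC | intermediate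
24 | (1S,2S,4R,5R,6R,8R,9R,10R)-8,9-epoxy-2,4-dihydroxy-10-(triethylsilyloxy)daucan-6-yl 3,4-dimethoxybenzoate | COc1ccc(C(=O)O[C@@H]2C[C@@]3(C)O[C@@H]3[C@H](O[Si](CC)(CC)CC)[C@]3(C)[C@@H](O)C[C@@](O)(C(C)C)[C@@H]23)cc1OC | intermediate
25 | (1S,2S,4R,5R,6R,8R,9R,10R)-2-acetoxy-8,9-epoxy-4-hydroxy-10-(triethylsilyloxy)daucan-6-yl 3,4-dimethoxybenzoate | COc1ccc(C(=O)O[C@@H]2C[C@@]3(C)O[C@@H]3[C@H](O[Si](CC)(CC)CC)[C@]3(C)[C@@H](OC(C)=O)C[C@@](O)(C(C)C)[C@@H]23)cc1OC | intermediate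
26 | (1R,2S,4R,5R,6R,8R,9R,10R)-2-acetoxy-8,9-epoxy-4,10-dihydroxydaucan-6-yl 3,4-dimethoxybenzoate (CNP0197096.5) | COc1ccc(C(=O)O[C@@H]2C[C@@]3(C)O[C@@H]3[C@H](O)[C@]3(C)[C@@H](OC(C)=O)C[C@@](O)(C(C)C)[C@@H]23)cc1OC | target

**Step count and risks**
Total step count: 16. Longest linear sequence: 16 steps (1 → 26); compounds 4, 10, 12 and 14 are purchased.

The stereochemical sense of three steps rests on models and analogy rather than on direct precedent for these substrates: the (R)-TRIP facial selectivity in steps 2 and 6, the chirality transfer in step 3, and the ring-fusion and C10 outcome of step 13.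

Step 13 (ring closure around the trans oxirane) is the most likely to fail. The product is strained, the samarium enolate can be protonated by the C4 hydroxyl, the epoxy aldehyde can be reduced, and a cis ring fusion is possible. The fallback sets out from 17 and comes back at 23, replacing the reductive metal enolate by a Lewis-acid Mukaiyama aldol on a bromine-free substrate. Dess–Martin oxidation of 17 gives the keto aldehyde (1R)-1-[(1R,2R,5S)-2-hydroxy-5-methyl-4-oxo-2-(propan-2-yl)cyclopentyl]-2-[(2R,3S)-3-formyl-2-methyloxiran-2-yl]ethyl 3,4-dimethoxybenzoate F6. Me3SiOTf and iPr2NEt in CH2Cl2 at −78 °C silylate the C4 alcohol and form, in the flask, the tetrasubstituted enol silane (1R)-2-[(2R,3S)-3-formyl-2-methyloxiran-2-yl]-1-[(1R,5R)-2-methyl-5-(propan-2-yl)-3,5-bis[(trimethylsilyl)oxy]cyclopent-2-en-1-yl]ethyl 3,4-dimethoxybenzoate F7. The silyl-triflate-activated aldehyde then closes ring B to (1R,4R,5R,6R,8R,9R,10R)-8,9-epoxy-2-oxo-4,10-bis(trimethylsilyloxy)daucan-6-yl 3,4-dimethoxybenzoate F8. Citric acid in MeOH gives the diol (1R,4R,5R,6R,8R,9R,10R)-8,9-epoxy-4,10-dihydroxy-2-oxodaucan-6-yl 3,4-dimethoxybenzoate F9, and Et3SiCl/imidazole silylates the secondary C10 alcohol to rejoin at 23.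

Step 11 (regioselective bromination at C1) can fail through enolisation toward C3, retro-aldol opening at the C4 alkoxide, or attack on the oxirane. The fallback sets out from 17 and comes back at 19, using thermodynamic instead of kinetic control. Me3SiOTf (4 equiv) and Et3N in CH2Cl2 at 0 → 23 °C under equilibrating conditions give the more substituted enol silane with both alcohols capped, (1R)-2-[(2R,3R)-2-methyl-3-{[(trimethylsilyl)oxy]methyl}oxiran-2-yl]-1-[(1R,5R)-2-methyl-5-(propan-2-yl)-3,5-bis[(trimethylsilyl)oxy]cyclopent-2-en-1-yl]ethyl 3,4-dimethoxybenzoate F4. NBS in THF at −78 °C brominates it to (1R)-1-[(1R,2R,5S)-5-bromo-5-methyl-4-oxo-2-(propan-2-yl)-2-[(trimethylsilyl)oxy]cyclopentyl]-2-[(2R,3R)-2-methyl-3-{[(trimethylsilyl)oxy]methyl}oxiran-2-yl]ethyl 3,4-dimethoxybenzoate F5, and citric acid in MeOH removes both silyl ethers to give 19.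

Step 4 (cyclopropane oxymercuration and oxygenation) can fail through α-mercuration of the ketone, loss of regiocontrol, or borohydride reduction of the ketone. The fallback sets out from 6 and comes back at 9, removing the ketone first and restoring it in a redox adjustment. NaBH4 in MeOH gives (1R,3R,4S,5S)-4-methyl-1-(propan-2-yl)bicyclo[3.1.0]hexan-3-ol F1 (either carbinol epimer serves). Oxymercuration with Hg(O2CCF3)2 in THF–H2O gives {[(1S,2R,4R,5S)-2,4-dihydroxy-5-methyl-2-(propan-2-yl)cyclopentyl]methyl}mercury trifluoroacetate F2, and NaBH4/O2 in DMF converts it into (1R,2S,3R,4R)-3-(hydroxymethyl)-2-methyl-4-(propan-2-yl)cyclopentane-1,4-diol F3. Dess–Martin oxidation of both the primary and the secondary alcohol then gives 9 directly, bypassing 8.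

Further compounds
F1 | step 4 | (1R,3R,4S,5S)-4-methyl-1-(propan-2-yl)bicyclo[3.1.0]hexan-3-ol | C[C@H]1[C@@H]2C[C@@]2(C[C@H]1O)C(C)C
F2 | step 4 | {[(1S,2R,4R,5S)-2,4-dihydroxy-5-methyl-2-(propan-2-yl)cyclopentyl]methyl}mercury trifluoroacetate | C[C@H]1[C@H](C[Hg]OC(=O)C(F)(F)F)[C@](O)(C(C)C)C[C@H]1O
F3 | step 4 | (1R,2S,3R,4R)-3-(hydroxymethyl)-2-methyl-4-(propan-2-yl)cyclopentane-1,4-diol | C[C@H]1[C@H](CO)[C@](O)(C(C)C)C[C@H]1O
F4 | step 11 | (1R)-2-[(2R,3R)-2-methyl-3-{[(trimethylsilyl)oxy]methyl}oxiran-2-yl]-1-[(1R,5R)-2-methyl-5-(propan-2-yl)-3,5-bis[(trimethylsilyl)oxy]cyclopent-2-en-1-yl]ethyl 3,4-dimethoxybenzoate | CC1=C(O[Si](C)(C)C)C[C@@](O[Si](C)(C)C)(C(C)C)[C@H]1[C@H](OC(=O)c2ccc(OC)c(OC)c2)C[C@@]3(C)O[C@@H]3CO[Si](C)(C)C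
F5 | step 11 | (1R)-1-[(1R,2R,5S)-5-bromo-5-methyl-4-oxo-2-(propan-2-yl)-2-[(trimethylsilyl)oxy]cyclopentyl]-2-[(2R,3R)-2-methyl-3-{[(trimethylsilyl)oxy]methyl}oxiran-2-yl]ethyl 3,4-dimethoxybenzoate | C[C@]1(Br)[C@H]([C@H](OC(=O)c2ccc(OC)c(OC)c2)C[C@@]3(C)O[C@@H]3CO[Si](C)(C)C)[C@](O[Si](C)(C)C)(C(C)C)CC1=O
F6 | step 13 | (1R)-1-[(1R,2R,5S)-2-hydroxy-5-methyl-4-oxo-2-(propan-2-yl)cyclopentyl]-2-[(2R,3S)-3-formyl-2-methyloxiran-2-yl]ethyl 3,4-dimethoxybenzoate | C[C@H]1[C@H]([C@H](OC(=O)c2ccc(OC)c(OC)c2)C[C@@]3(C)O[C@@H]3C=O)[C@](O)(C(C)C)CC1=O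
F7 | step 13 | (1R)-2-[(2R,3S)-3-formyl-2-methyloxiran-2-yl]-1-[(1R,5R)-2-methyl-5-(propan-2-yl)-3,5-bis[(trimethylsilyl)oxy]cyclopent-2-en-1-yl]ethyl 3,4-dimethoxybenzoate | CC1=C(O[Si](C)(C)C)C[C@@](O[Si](C)(C)C)(C(C)C)[C@H]1[C@H](OC(=O)c2ccc(OC)c(OC)c2)C[C@@]3(C)O[C@@H]3C=O
F8 | step 13 | (1R,4R,5R,6R,8R,9R,10R)-8,9-epoxy-2-oxo-4,10-bis(trimethylsilyloxy)daucan-6-yl 3,4-dimethoxybenzoate | COc1ccc(C(=O)O[C@@H]2C[C@@]3(C)O[C@@H]3[C@H](O[Si](C)(C)C)[C@]3(C)C(=O)C[C@@](O[Si](C)(C)C)(C(C)C)[C@@H]23)cc1OC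
F9 | step 13 | (1R,4R,5R,6R,8R,9R,10R)-8,9-epoxy-4,10-dihydroxy-2-oxodaucan-6-yl 3,4-dimethoxybenzoate | COc1ccc(C(=O)O[C@@H]2C[C@@]3(C)O[C@@H]3[C@H](O)[C@]3(C)C(=O)C[C@@](O)(C(C)C)[C@@H]23)cc1OC
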